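**Retrosynthetic overview**
- Alkene fragment: 3,4,5-trimethoxybenzaldehyde 1 → (carbinol 2, not isolated) → (E)-isoelemicin 3, which carries Cα (aryl-bearing), Cβ (methyl-bearing) and the E geometry that becomes trans.
- Oxygenated ring: the C2v-symmetric 4-bromo-2,6-dimethoxyphenol 4 is oxidatively demethylated to the non-aromatic, unsymmetrical o-quinone 5; one operation breaks both aromaticity and symmetry.
- Key disconnection: both C–O bonds of the dioxane ring of bromide 6 at once, i.e. a catalytic asymmetric inverse-electron-demand oxa-[4+2] of 5 with 3. This is the only ring formed, and it sets both stereocentres.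
- Last disconnection: the aryl–vinyl bond. Heck coupling of 6 with acrolein diethyl acetal (acetal 7, not isolated) and hydrolysis give the target 8.

**Notation and assumptions**
- Labels: Cα = aryl-bearing ring carbon, Cβ = methyl-bearing ring carbon. Oa = ring oxygen on the aromatic carbon next to the OMe-bearing carbon (in quinone 5, the carbonyl oxygen next to C–OMe). Ob = the other ring oxygen. The target has Cβ–Oa and Cα–Ob, both centres S, trans.
- Which enantiomer of the acid catalyst gives the (2S,3S) series cannot be predicted with certainty. It is chosen by trial, from the outcome of the first run (chiral HPLC, ECD).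

**Step 1**
Reactants: 1 3,4,5-trimethoxybenzaldehyde
Product: 3 (E)-isoelemicin [(E)-1,2,3-trimethoxy-5-(prop-1-enyl)benzene], via carbinol 2 (not isolated)
Conditions: EtMgBr (1.2 equiv), THF, 0 °C to rt; cold 1 M HCl quench, extract into toluene; then p-TsOH·H2O (2 mol%), toluene, reflux, Dean–Stark
Reagents that add atoms: ethylmagnesium bromide, CC[Mg]Br
Why: Grignard addition to the aldehyde followed by acid-catalysed E1 dehydration of the benzylic carbinol under thermodynamic control gives the conjugated (E)-propenylarene (E:Z about 95:5 or better), and no stereocentre is carried forward.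

**Step 2**
Reactants: 4 4-bromo-2,6-dimethoxyphenol; 3 (E)-isoelemicin
Product: 6 (2S,3S)-7-bromo-5-methoxy-3-methyl-2-(3,4,5-trimethoxyphenyl)-2,3-dihydro-1,4-benzodioxine, via o-quinone 5 (not isolated)
Conditions: IBX (1.1 equiv, on 1.3 equiv of 4), DMF, 0 °C to rt, dark; cold H2O/CH2Cl2 partition, dry (MgSO4, then 4 Å MS); then 3 (1.0 equiv), IDPi (imidodiphosphorimidate from two like-configured 3,3'-bis[3,5-bis(trifluoromethyl)phenyl]-1,1'-bi-2-naphthol units, N-trifluoromethanesulfonyl groups on both phosphorus atoms; 5 mol%, enantiomer chosen for the 2S,3S series), CH2Cl2, −40 °C; Et3N quench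
Reagents that add atoms: 2-iodoxybenzoic acid (IBX), O=C1OI(=O)(O)c2ccccc12
Why: Proposed new method: the pentavalent iodine reagent delivers oxygen to a methoxy-bearing ortho carbon of 4 and methanol is expelled (oxidative demethylation, known for 2,6-dimethoxyphenols), which gives quinone 5; the confined chiral Brønsted acid should bind Ob, the more basic carbonyl oxygen (it receives vinylogous donation from OMe and Br), so that the nucleophilic Cβ of the (E)-alkene attacks Oa on one face inside the chiral pocket and Cα closes onto Ob in a concerted, asynchronous oxa-Diels–Alder reaction that re-aromatises the ring, turns the E geometry into the trans relationship and sets both stereocentres as (2S,3S) under catalyst control; the closest known reaction types are the uncatalysed hetero-Diels–Alder reaction of o-quinones with (E)-propenylarenes to trans-1,4-benzodioxanes and imidodiphosphorimidate-catalysed asymmetric [4+2] additions of styrenes to O-protonated carbonyl heterodienes (intermolecular Prins-type dioxane formation).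

**Step 3**
Reactants: 6 (2S,3S)-7-bromo-5-methoxy-3-methyl-2-(3,4,5-trimethoxyphenyl)-2,3-dihydro-1,4-benzodioxine
Product: 8 (E)-3-[(2S,3S)-8-methoxy-2-methyl-3-(3,4,5-trimethoxyphenyl)-2,3-dihydro-1,4-benzodioxin-6-yl]prop-2-enal (target), via diethyl acetal 7 (not isolated)
Conditions: acrolein diethyl acetal (3 equiv), Pd(OAc)2 (3 mol%), n-Bu4NOAc (2 equiv), K2CO3 (1.5 equiv), KCl (1 equiv), DMF, 90 °C; then 2 N HCl, rt, 15 min
Reagents that add atoms: acrolein diethyl acetal (3,3-diethoxyprop-1-ene), C=CC(OCC)OCC; water, O
Why: A phosphine-free Mizoroki–Heck reaction (zerovalent palladium inserts into the C–Br bond, syn insertion, β-hydride elimination towards the benzylic position) gives the (E)-cinnamyl acetal, and brief dilute acid unmasks the (E)-enal while the two ring stereocentres, both ether carbons, are untouched.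

**Compound list**
1 | 3,4,5-trimethoxybenzaldehyde | COc1cc(C=O)cc(OC)c1OC | starting material
2 | 1-(3,4,5-trimethoxyphenyl)propan-1-ol (racemic) | CCC(O)c1cc(OC)c(OC)c(OC)c1 | intermediate
3 | (E)-isoelemicin, (E)-1,2,3-trimethoxy-5-(prop-1-enyl)benzene | C/C=C/c1cc(OC)c(OC)c(OC)c1 | intermediate
4 | 4-bromo-2,6-dimethoxyphenol | COc1cc(Br)cc(OC)c1O | starting material
5 | 5-bromo-3-methoxycyclohexa-3,5-diene-1,2-dione (o-quinone) | COC1=CC(Br)=CC(=O)C1=O | intermediate
6 | (2S,3S)-7-bromo-5-methoxy-3-methyl-2-(3,4,5-trimethoxyphenyl)-2,3-dihydro-1,4-benzodioxine | COc1cc([C@@H]2Oc3cc(Br)cc(OC)c3O[C@H]2C)cc(OC)c1OC | intermediate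
7 | (2S,3S)-7-[(E)-3,3-diethoxyprop-1-enyl]-5-methoxy-3-methyl-2-(3,4,5-trimethoxyphenyl)-2,3-dihydro-1,4-benzodioxine | COc1cc([C@@H]2Oc3cc(/C=C/C(OCC)OCC)cc(OC)c3O[C@H]2C)cc(OC)c1OC | intermediate
8 | (E)-3-[(2S,3S)-8-methoxy-2-methyl-3-(3,4,5-trimethoxyphenyl)-2,3-dihydro-1,4-benzodioxin-6-yl]prop-2-enal | COc1cc([C@@H]2Oc3cc(/C=C/C=O)cc(OC)c3O[C@H]2C)cc(OC)c1OC | target

**Totals**
Total step count: 3. Longest linear sequence: 3 (1 → 3 → 6 → 8).

**Steps most likely to fail, with fallbacks**

Step 2 (highest risk). The cycloaddition is untested as an asymmetric reaction. Possible failures are low ee, C-alkylation of the quinone instead of O,O-addition, the regioisomer with Cβ on Ob, or acid-induced dimerisation of 3. Regiochemistry should be confirmed by HMBC on 6 before going on.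
The fallback sets out from o-quinone 5 and comes back at bromide 6; chirality is put in by aminocatalysis instead.
- Quinone 5, made from 4 as in step 2, is treated with propanal (3 equiv), (S)-α,α-diphenylprolinol trimethylsilyl ether (10 mol%) and benzoic acid (10 mol%) in CH2Cl2 at −20 °C. The enamine carbon attacks Oa and the phenoxide closes on the iminium carbon. After hydrolysis this gives the lactol (3S)-7-bromo-5-methoxy-3-methyl-2,3-dihydro-1,4-benzodioxin-2-ol F1. This is enamine-mediated α-aryloxylation of an aldehyde by an o-quinone, a known reaction type; Cβ is set by the shielded enamine face.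
- 3,4,5-Trimethoxyphenylmagnesium bromide (2.5 equiv, THF, −40 to 0 °C, cold dilute HCl quench) adds to the open aldehyde form. This gives the diol (2S)-2-(4-bromo-2-hydroxy-6-methoxyphenoxy)-1-(3,4,5-trimethoxyphenyl)propan-1-ol F2 as both C1 epimers.
- Amberlyst 15 in CH2Cl2 at rt ionises the benzylic alcohol and the free phenol closes the ring. Either epimer gives the thermodynamically preferred trans isomer, which is 6.

Step 3. The electron-rich aryl bromide may undergo oxidative addition slowly, or β-hydride elimination may go towards the acetal carbon and give the 3-arylpropanoate ester.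
The fallback sets out from 6 and comes back at 8, without palladium.
- Bromine–lithium exchange (n-BuLi, 1.05 equiv, THF, −78 °C), then DMF and a water quench, gives (2S,3S)-8-methoxy-2-methyl-3-(3,4,5-trimethoxyphenyl)-2,3-dihydro-1,4-benzodioxine-6-carbaldehyde F3.
- Wittig homologation with (triphenylphosphoranylidene)acetaldehyde (1.2 equiv, toluene, 80 °C) gives the (E)-enal 8.

Step 1. The acid dehydration may dimerise the electron-rich styrene or leave too much Z isomer.
The fallback sets out from 1 and comes back at 3, without Brønsted acid.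
- Wittig olefination with ethylidenetriphenylphosphorane (EtPPh3Br, KOt-Bu, THF, 0 °C) gives the Z-rich alkene (Z)-1,2,3-trimethoxy-5-(prop-1-enyl)benzene F4, mixed with some 3.
- PdCl2(MeCN)2 (2 mol%) in CH2Cl2 at rt equilibrates the mixture to the E isomer 3.

**Further compounds**
F1 | step 2 | (3S)-7-bromo-5-methoxy-3-methyl-2,3-dihydro-1,4-benzodioxin-2-ol (anomer mixture) | OC1Oc2cc(Br)cc(OC)c2O[C@H]1C
F2 | step 2 | (2S)-2-(4-bromo-2-hydroxy-6-methoxyphenoxy)-1-(3,4,5-trimethoxyphenyl)propan-1-ol (C1 epimer mixture) | COc1cc(C(O)[C@H](C)Oc2c(O)cc(Br)cc2OC)cc(OC)c1OC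
F3 | step 3 | (2S,3S)-8-methoxy-2-methyl-3-(3,4,5-trimethoxyphenyl)-2,3-dihydro-1,4-benzodioxine-6-carbaldehyde | COc1cc([C@@H]2Oc3cc(C=O)cc(OC)c3O[C@H]2C)cc(OC)c1OC
F4 | step 1 | (Z)-1,2,3-trimethoxy-5-(prop-1-enyl)benzene | C/C=C\c1cc(OC)c(OC)c(OC)c1
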